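The whole route rests on disconnecting the butyrolactone at its C5H2–O1 bond. Before the C3 side chain is attached, the ring carbons C3 and C5 are both CH2 groups flanking C4, so removal of O1 uncovers an achiral precursor, 3-(3,4-dimethoxybenzyl)cyclobutanone. A catalytic enantioselective Baeyer–Villiger oxidation lets one of the two enantiotopic CH2 groups migrate from the carbonyl carbon to oxygen: this closes the five-membered lactone through C5–O1 and sets C4 (R) in one operation. The lactone enolate is then alkylated anti to the C4 benzyl group with a 4-(bromomethyl)-2-pyrone-6-carboxylate, setting C3 (R), and ester hydrolysis gives the target.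

Key step: step 3

Assumption (remark on the chemistry): the sense of induction of the phosphoric acid for a 3-benzyl substituent is fixed by a pilot run with chiral HPLC correlation; the (S)-acid is written as the working choice and its antipode serves equally.

Step 1
Reactants: 1 methyl eugenol (4-allyl-1,2-dimethoxybenzene); 2 trichloroacetyl chloride
Product: 4 (±)-2,2-dichloro-3-(3,4-dimethoxybenzyl)cyclobutan-1-one, via dichloroketene 3 (not isolated)
Conditions: Cl3CCOCl, Zn–Cu couple, POCl3, Et2O, reflux
Reagents that add atoms: none
Why: Zinc dechlorinates 2 to dichloroketene, which adds to the terminal alkene of 1 in a thermal [2+2] ketene–alkene cycloaddition with the carbonyl carbon bonding to the terminal CH2 (the stereocentre formed is racemic and is erased in step 2), while POCl3 ties up ZnCl2 and spares the electron-rich arene.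

Step 2
Reactants: 4 (±)-2,2-dichloro-3-(3,4-dimethoxybenzyl)cyclobutan-1-one
Product: 5 3-(3,4-dimethoxybenzyl)cyclobutan-1-one
Conditions: Zn dust, AcOH, 70 °C
Reagents that add atoms: none
Why: Reductive dehalogenation of an α,α-dichloroketone by zinc in acetic acid removes both chlorines through zinc enolates and leaves the achiral, mirror-symmetric 3-substituted cyclobutanone.

Step 3
Reactants: 5 3-(3,4-dimethoxybenzyl)cyclobutan-1-one
Product: 7 (R)-4-(3,4-dimethoxybenzyl)dihydrofuran-2(3H)-one, via Criegee perhydrate 6 (not isolated)
Conditions: (S)-3,3'-di(pyren-1-yl)-5,5',6,6',7,7',8,8'-octahydro-1,1'-binaphthalene-2,2'-diyl hydrogen phosphate (10 mol%), 30% aq. H2O2 (1.5 equiv), CHCl3, −40 °C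
Reagents that add atoms: hydrogen peroxide, OO
Why: The chiral Brønsted acid activates the strained ketone for addition of H2O2 to give Criegee perhydrate 6 and then holds it by hydrogen bonds to its OH and OOH groups, so that only one of the two enantiotopic ring CH2 groups is antiperiplanar to the O–O bond and migrates from the carbonyl carbon to oxygen as water leaves. The closest known reaction type is the chiral phosphoric acid-catalysed asymmetric Baeyer–Villiger desymmetrisation of 3-substituted cyclobutanones with aqueous H2O2. The oxolan-2-one ring is closed by a concerted 1,2-shift ring expansion of the cyclobutane (four- to five-membered), in which the C5–O1 bond forms as the C–C(=O) bond breaks, rather than by an exo or endo cyclisation. The only new stereocentre, lactone C4 (the prochiral C3 of 5), is set by the catalyst through its choice between the two enantiotopic CH2 groups; nothing in the substrate biases it. The step needs enantiotopic-group selectivity only: the mirror plane of 5 makes both migrating carbons constitutionally identical, so no regiochemical question arises, and the 3-benzyl group is the handle by which the catalyst pocket tells them apart. It also needs chemoselectivity for the ketone, secured by ring strain (fast perhydrate formation and migration at −40 °C) and by the inertness of the veratryl ring and benzylic CH2 to dilute H2O2.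

Step 4
Reactants: 8 diethyl oxalate; 9 ethyl 3-methylbut-2-enoate
Product: 11 ethyl 4-methyl-2-oxo-2H-pyran-6-carboxylate, via enol diester 10 (not isolated)
Conditions: KOEt, Et2O–EtOH, 0 °C to rt; 1 M HCl work-up; then TsOH·H2O (cat.), toluene, reflux (EtOH distilled off)
Reagents that add atoms: none
Why: Vinylogous (γ-selective) Claisen condensation of the potassium dienolate of 9 with diethyl oxalate gives enol diester 10, whose enol oxygen lactonises onto the distal ester under acid with loss of ethanol (the classical oxalate route to 2-pyrone-6-carboxylates), the double-bond isomers of 10 equilibrating through the keto tautomer.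

Step 5
Reactants: 11 ethyl 4-methyl-2-oxo-2H-pyran-6-carboxylate
Product: 12 ethyl 4-(bromomethyl)-2-oxo-2H-pyran-6-carboxylate
Conditions: NBS (1.0 equiv), AIBN (cat.), PhCF3, 85 °C
Reagents that add atoms: N-bromosuccinimide, O=C1CCC(=O)N1Br
Why: Wohl–Ziegler radical bromination at the only allylic methyl group, the ester-deactivated pyrone ring being a poor partner for ionic ring bromination under radical-chain conditions.

Step 6
Reactants: 7 (R)-4-(3,4-dimethoxybenzyl)dihydrofuran-2(3H)-one; 12 ethyl 4-(bromomethyl)-2-oxo-2H-pyran-6-carboxylate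
Product: 14 ethyl 4-{[(3R,4R)-4-(3,4-dimethoxybenzyl)-2-oxotetrahydrofuran-3-yl]methyl}-2-oxo-2H-pyran-6-carboxylate, via lithium enolate 13 (not isolated)
Conditions: LiN(SiMe3)2 (1.05 equiv), THF, −78 °C; then inverse addition to 12 (1.2 equiv), THF–DMPU, −78 °C; AcOH quench at −78 °C
Reagents that add atoms: none
Why: Enolate alkylation (SN2) of lithium enolate 13 by the primary allylic bromide 12 on the face anti to the C4 benzyl group (1,2-induction on the planar five-membered enolate) sets C3 as R and gives the trans (3R,4R) lactone, inverse addition keeping the electrophile in excess so that alkylation outruns proton transfer and conjugate addition.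

Step 7
Reactants: 14 ethyl 4-{[(3R,4R)-4-(3,4-dimethoxybenzyl)-2-oxotetrahydrofuran-3-yl]methyl}-2-oxo-2H-pyran-6-carboxylate
Product: 15 4-{[(3R,4R)-4-(3,4-dimethoxybenzyl)-2-oxotetrahydrofuran-3-yl]methyl}-2-oxo-2H-pyran-6-carboxylic acid
Conditions: 6 M HCl, 1,4-dioxane, 80 °C
Reagents that add atoms: water, O
Why: Acid-catalysed acyl–oxygen ester hydrolysis (AAC2) cleaves the ethyl ester, while the γ-lactone and the 2-pyrone (both favoured in their closed forms in aqueous acid), the aryl methyl ethers and the thermodynamically preferred trans C3/C4 arrangement should be retained.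

Compound list
1 | methyl eugenol (4-allyl-1,2-dimethoxybenzene) | C=CCc1ccc(OC)c(OC)c1 | starting material
2 | trichloroacetyl chloride | ClC(=O)C(Cl)(Cl)Cl | starting material
3 | dichloroketene (not isolated) | O=C=C(Cl)Cl | intermediate
4 | (±)-2,2-dichloro-3-(3,4-dimethoxybenzyl)cyclobutan-1-one | COc1ccc(CC2CC(=O)C2(Cl)Cl)cc1OC | intermediate
5 | 3-(3,4-dimethoxybenzyl)cyclobutan-1-one | COc1ccc(CC2CC(=O)C2)cc1OC | intermediate
6 | Criegee perhydrate, 3-(3,4-dimethoxybenzyl)-1-hydroperoxycyclobutan-1-ol (not isolated) | COc1ccc(CC2CC(O)(OO)C2)cc1OC | intermediate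
7 | (R)-4-(3,4-dimethoxybenzyl)dihydrofuran-2(3H)-one | COc1ccc(C[C@H]2COC(=O)C2)cc1OC | intermediate
8 | diethyl oxalate | CCOC(=O)C(=O)OCC | starting material
9 | ethyl 3-methylbut-2-enoate | CCOC(=O)C=C(C)C | starting material
10 | diethyl (2Z,4Z)-2-hydroxy-4-methylhexa-2,4-dienedioate (enol diester, not isolated) | CCOC(=O)/C(O)=C/C(C)=C\C(=O)OCC | intermediate
11 | ethyl 4-methyl-2-oxo-2H-pyran-6-carboxylate | CCOC(=O)c1cc(C)cc(=O)o1 | intermediate
12 | ethyl 4-(bromomethyl)-2-oxo-2H-pyran-6-carboxylate | CCOC(=O)c1cc(CBr)cc(=O)o1 | intermediate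
13 | lithium enolate of 7, lithium (R)-3-(3,4-dimethoxybenzyl)-2,3-dihydrofuran-5-olate (not isolated) | [Li+].COc1ccc(C[C@H]2COC([O-])=C2)cc1OC | intermediate
14 | ethyl 4-{[(3R,4R)-4-(3,4-dimethoxybenzyl)-2-oxotetrahydrofuran-3-yl]methyl}-2-oxo-2H-pyran-6-carboxylate | COc1ccc(C[C@H]2COC(=O)[C@@H]2Cc2cc(C(=O)OCC)oc(=O)c2)cc1OC | intermediate
15 | 4-{[(3R,4R)-4-(3,4-dimethoxybenzyl)-2-oxotetrahydrofuran-3-yl]methyl}-2-oxo-2H-pyran-6-carboxylic acid | COc1ccc(C[C@H]2COC(=O)[C@@H]2Cc2cc(C(=O)O)oc(=O)c2)cc1OC | target

Total step count: 7. Longest linear sequence: 5 steps (steps 1, 2, 3, 6, 7); steps 4 and 5 build the pyrone fragment in parallel.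

Steps most likely to fail

Step 6. The enolate may transfer a proton from the acidic CH2Br or pyronyl-CH2 positions, or add in conjugate or acyl fashion to the electron-poor pyrone, instead of undergoing clean SN2 alkylation. The fallback sets out from 7 and comes back at the target 15, making step 7 unnecessary. Enolate 13 would instead be alkylated with 3,4,5-tris(benzyloxy)benzyl bromide F1 (from the commercial benzylic alcohol with PBr3, CH2Cl2, 0 °C), a benzylic bromide with no acidic or Michael-acceptor sites. This should give (3R,4R)-4-(3,4-dimethoxybenzyl)-3-[3,4,5-tris(benzyloxy)benzyl]dihydrofuran-2(3H)-one F2 with the same anti selectivity. Hydrogenolysis (H2, 10% Pd/C, EtOAc–EtOH) would free (3R,4R)-4-(3,4-dimethoxybenzyl)-3-(3,4,5-trihydroxybenzyl)dihydrofuran-2(3H)-one F3. Oxidative cleavage of the pyrogallol ring with peracetic acid in AcOH at room temperature should then give 15 directly. The sequence is oxidation to the hydroxy-o-quinone, Baeyer–Villiger-type insertion to the hydroxymuconic anhydride, and closure of the enol oxygen onto the distal acyl group. Because the 3,4,5-trihydroxyphenyl ring is symmetric, cleavage of either C(OH)–C(OH) bond gives the same 4-substituted 2-pyrone-6-carboxylic acid.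

Step 3. Discrimination between the enantiotopic CH2 groups may be insufficient for a flexible 3-benzyl (as opposed to 3-aryl) substituent, giving lactone of low enantiomeric purity. The fallback sets out from 5 and comes back at 7. Enantioselective deprotonation of 5 with C2-symmetric lithium bis(1-phenylethyl)amide (the antipode that gives F4, chosen by a pilot run) and in situ trapping with Et3SiCl in THF at −100 °C would give (R)-{[3-(3,4-dimethoxybenzyl)cyclobut-1-en-1-yl]oxy}triethylsilane F4. Ozonolysis of the enol ether double bond (O3 dosed to the end point, CH2Cl2–MeOH, −78 °C) followed by NaBH4 would give (R)-4-(3,4-dimethoxyphenyl)-3-(hydroxymethyl)butanoic acid F5 as its sodium salt. The acid would be freed at 0 °C and closed at once under Mitsunobu conditions (PPh3, DIAD, THF, 0 °C). There the carboxylate oxygen displaces the activated primary carbon, so the ring again closes at the CH2–O bond. Any material that lactonises spontaneously is the same compound 7.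

Step 5. Ionic bromination of the pyrone ring or double bromination of the methyl group may compete with the radical monosubstitution. The fallback sets out from 11 and comes back at 12. Allylic oxidation of the methyl group with SeO2 (1,4-dioxane, reflux) would give ethyl 4-formyl-2-oxo-2H-pyran-6-carboxylate F6. Luche reduction (NaBH4, CeCl3·7H2O, MeOH, −78 °C) would give ethyl 4-(hydroxymethyl)-2-oxo-2H-pyran-6-carboxylate F7. Appel bromination (CBr4, PPh3, CH2Cl2, 0 °C) would then return bromide 12.

Further compounds
F1 | step 6 | 3,4,5-tris(benzyloxy)benzyl bromide | BrCc1cc(OCc2ccccc2)c(OCc2ccccc2)c(OCc2ccccc2)c1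
F2 | step 6 | (3R,4R)-4-(3,4-dimethoxybenzyl)-3-[3,4,5-tris(benzyloxy)benzyl]dihydrofuran-2(3H)-one | COc1ccc(C[C@H]2COC(=O)[C@@H]2Cc2cc(OCc3ccccc3)c(OCc3ccccc3)c(OCc3ccccc3)c2)cc1OC
F3 | step 6 | (3R,4R)-4-(3,4-dimethoxybenzyl)-3-(3,4,5-trihydroxybenzyl)dihydrofuran-2(3H)-one | COc1ccc(C[C@H]2COC(=O)[C@@H]2Cc2cc(O)c(O)c(O)c2)cc1OC
F4 | step 3 | (R)-{[3-(3,4-dimethoxybenzyl)cyclobut-1-en-1-yl]oxy}triethylsilane | COc1ccc(C[C@H]2C=C(O[Si](CC)(CC)CC)C2)cc1OC
F5 | step 3 | (R)-4-(3,4-dimethoxyphenyl)-3-(hydroxymethyl)butanoic acid | COc1ccc(C[C@@H](CO)CC(=O)O)cc1OC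
F6 | step 5 | ethyl 4-formyl-2-oxo-2H-pyran-6-carboxylate | CCOC(=O)c1cc(C=O)cc(=O)o1
F7 | step 5 | ethyl 4-(hydroxymethyl)-2-oxo-2H-pyran-6-carboxylate | CCOC(=O)c1cc(CO)cc(=O)o1
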